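**Plan**
- Retrosynthetic cuts, in order: the C3a–CH2 bond of the angular prenyl group (retro-Claisen to an O4 1,1-dimethylallyl ether), the C7–prenyl bond, the O1–C2 bond of ring B (re-expansion to a 3-hydroxy-2,2-dimethylchroman), the benzylic C–O bond of a chromene oxide, the pyran C4–C4a bond (aryl propargyl ether), and the aryl–acyl bond.
- Enabling feature: in benzofuran numbering (O1, C2, C3, C3a, C4–C7, C7a; ring A the carbocycle, ring B the dihydrofuran) C2 carries both O1 and the CMe2OH carbon. Ring B is therefore the ring-contracted isomer of the O1–CMe2–CHOH–CH2 unit of a chroman-3-ol.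
- Forward order: ring A is phloroglucinol. Acylation, para-O-propargylation, MOM protection of both ortho hydroxyls and a propargyl Claisen/6π closure build the pyran ring with the acyl group necessarily at C6. Epoxidation and benzylic hydrogenolysis give the chroman-3-ol, and triflate solvolysis contracts it to ring B. C7 is then prenylated, and the C3a prenyl group arrives last by a dearomatising Claisen shift from O4.
- Stereochemistry: C2 comes from the Jacobsen epoxidation ((R,R) catalyst, 3R carbinol) and is inverted once in the contraction to 2S. C3a is set by substrate control, the allyl unit migrating to the ring face anti to the C2 side chain (3aS).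

Key step: step 7

Remark: the target is drawn as its C4-keto/C6-enol tautomer; the enolised β-triketone is treated as one compound in whichever tautomeric form it adopts.

**Step 1**
Reactants: 1 phloroglucinol; 2 isovaleryl chloride
Product: 3 1-(2,4,6-trihydroxyphenyl)-3-methylbutan-1-one
Conditions: AlCl3, CH2Cl2–MeNO2, 0 → 40 °C; aq. HCl work-up
Reagents that add atoms: none
Why: Friedel–Crafts C-acylation of the threefold-symmetric triol can give only one monoketone, and the chelated acyl group deactivates the ring against a second acylation.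

**Step 2**
Reactants: 3 1-(2,4,6-trihydroxyphenyl)-3-methylbutan-1-one; 4 3-chloro-3-methylbut-1-yne
Product: 5 1-[2,6-dihydroxy-4-(2-methylbut-3-yn-2-yloxy)phenyl]-3-methylbutan-1-one
Conditions: K2CO3 (1.2 equiv), KI (cat.), CuI (cat.), acetone, 50 °C
Reagents that add atoms: none
Why: Copper-assisted Williamson-type O-alkylation with a tertiary propargylic chloride takes the para hydroxyl, the most acidic one and the only one not hydrogen-bonded to the ketone, which is the usual site of mono-O-alkylation in 2,4,6-trihydroxyaryl ketones.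

**Step 3**
Reactants: 5 1-[2,6-dihydroxy-4-(2-methylbut-3-yn-2-yloxy)phenyl]-3-methylbutan-1-one
Product: 6 1-[2,6-bis(methoxymethoxy)-4-(2-methylbut-3-yn-2-yloxy)phenyl]-3-methylbutan-1-one
Conditions: NaH (2.2 equiv), MOMCl, DMF, 0 °C
Reagents that add atoms: chloromethyl methyl ether, COCCl
Why: Williamson etherification of the two phenoxides protects both chelated hydroxyls, which later leaves the para oxygen as the only one able to close the pyran ring.

**Step 4**
Reactants: 6 1-[2,6-bis(methoxymethoxy)-4-(2-methylbut-3-yn-2-yloxy)phenyl]-3-methylbutan-1-one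
Product: 7 1-[5,7-bis(methoxymethoxy)-2,2-dimethyl-2H-chromen-6-yl]-3-methylbutan-1-one
Conditions: N,N-diethylaniline, 150 °C
Reagents that add atoms: none
Why: Propargyl Claisen rearrangement to either of the two equivalent ortho carbons, 1,5-hydrogen shift and oxa-6π electrocyclisation give the 2,2-dimethylchromene, and because only the former ether oxygen is free the acyl group must end at C6 between the two MOM ethers.

**Step 5**
Reactants: 7 1-[5,7-bis(methoxymethoxy)-2,2-dimethyl-2H-chromen-6-yl]-3-methylbutan-1-one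
Product: 8 1-[(3R,4R)-3,4-epoxy-5,7-bis(methoxymethoxy)-2,2-dimethyl-3,4-dihydro-2H-chromen-6-yl]-3-methylbutan-1-one
Conditions: (R,R)-[N,N′-bis(3,5-di-tert-butylsalicylidene)cyclohexane-1,2-diaminato]MnCl (trivalent manganese, 4 mol%), 4-phenylpyridine N-oxide, NaOCl (aq, pH 11.3), CH2Cl2, 0 °C; crude product passed through basic alumina and used at once
Reagents that add atoms: sodium hypochlorite, [Na+].[O-]Cl
Why: Jacobsen–Katsuki epoxidation, for which cis-disubstituted 2,2-dimethylchromenes are the model substrates; the (R,R) catalyst delivers oxygen to the face that gives the (3R,4R) oxide, there is no other alkene, and the buffered basic medium spares the acid-labile benzylic epoxide and the acetals.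

**Step 6**
Reactants: 8 1-[(3R,4R)-3,4-epoxy-5,7-bis(methoxymethoxy)-2,2-dimethyl-3,4-dihydro-2H-chromen-6-yl]-3-methylbutan-1-one
Product: 9 1-[(3R)-3-hydroxy-5,7-bis(methoxymethoxy)-2,2-dimethyl-3,4-dihydro-2H-chromen-6-yl]-3-methylbutan-1-one
Conditions: H2 (1 atm), Pd/C, EtOAc, Et3N (1 mol%), 23 °C
Reagents that add atoms: none
Why: Catalytic hydrogenolysis cleaves only the benzylic C4–O bond of the aryl epoxide, so the C3–O bond and its (R) configuration are retained; the doubly ortho-substituted ketone and the MOM ethers are not reduced, and the trace of amine suppresses acid-induced isomerisation to the chroman-3-one (Meinwald rearrangement).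

**Step 7**
Reactants: 9 1-[(3R)-3-hydroxy-5,7-bis(methoxymethoxy)-2,2-dimethyl-3,4-dihydro-2H-chromen-6-yl]-3-methylbutan-1-one
Product: 12 1-[(2S)-2-(2-hydroxypropan-2-yl)-4,6-bis(methoxymethoxy)-2,3-dihydro-1-benzofuran-5-yl]-3-methylbutan-1-one, via chroman-3-yl triflate 10 (not isolated), via bicyclic aryloxiranium ion 11 (not isolated)
Conditions: Tf2O, 2,6-lutidine, CH2Cl2, −78 °C; then THF–H2O, NaHCO3, −78 → 23 °C
Reagents that add atoms: water, O
Why: O-Triflation gives 10; in the half-chair that places the triflate pseudo-equatorial the O1–C2 ring bond is antiperiplanar to C3–OTf, so a lone pair of the aryl ether oxygen displaces triflate from the rear to give the oxiranium ion 11, whose charge sits largely on the tertiary carbon, and water opens it there, cutting the old O1–CMe2 bond. This is anchimerically assisted solvolysis, the known contraction of 3-sulfonyloxy-2,2-dimethylchromans to 2-(2-hydroxypropan-2-yl)-2,3-dihydrobenzofurans. The O1–C bond formation is 3-exo-tet with respect to the oxiranium and 5-exo-tet with respect to the emerging dihydrofuran, the triflate leaving outside both rings. The one new stereocentre, C2 of the dihydrobenzofuran, results from clean inversion of the (3R) carbinol carbon fixed in step 5 and becomes (2S). The step needs capture by water at the tertiary carbon rather than proton loss to an isopropenyl group or return to the pyran; this is secured by adding buffered aqueous THF to the cold triflate so that water is in large excess while ionisation proceeds, and by the gem-dimethyl group, which localises the charge. The two MOM ethers leave no phenol for Tf2O and twist the ketone out of conjugation, so O1 keeps its donor strength.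

**Step 8**
Reactants: 12 1-[(2S)-2-(2-hydroxypropan-2-yl)-4,6-bis(methoxymethoxy)-2,3-dihydro-1-benzofuran-5-yl]-3-methylbutan-1-one
Product: 13 1-[(2S)-4,6-dihydroxy-2-(2-hydroxypropan-2-yl)-2,3-dihydro-1-benzofuran-5-yl]-3-methylbutan-1-one
Conditions: HCl (3 M aq), MeOH, 40 °C
Reagents that add atoms: none
Why: Acid-catalysed acetal exchange with methanol removes both MOM groups, helped by the neighbouring carbonyl, under conditions too mild to ionise the tertiary alcohol, and no stereocentre is involved.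

**Step 9**
Reactants: 13 1-[(2S)-4,6-dihydroxy-2-(2-hydroxypropan-2-yl)-2,3-dihydro-1-benzofuran-5-yl]-3-methylbutan-1-one; 14 prenyl bromide
Product: 15 1-[(2S)-4,6-dihydroxy-2-(2-hydroxypropan-2-yl)-7-(3-methylbut-2-en-1-yl)-2,3-dihydro-1-benzofuran-5-yl]-3-methylbutan-1-one
Conditions: 14 (1.05 equiv), KOH (aq, 10%), 0 → 23 °C
Reagents that add atoms: none
Why: C-Alkylation of the phloroglucinol-type phenoxide with an allylic bromide in a protic medium, which hydrogen-bonds the oxygens and steers the ambident anion to carbon; C7 is the only ring carbon that can rearomatise by proton loss.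

**Step 10**
Reactants: 15 1-[(2S)-4,6-dihydroxy-2-(2-hydroxypropan-2-yl)-7-(3-methylbut-2-en-1-yl)-2,3-dihydro-1-benzofuran-5-yl]-3-methylbutan-1-one; 4 3-chloro-3-methylbut-1-yne
Product: 16 1-[(2S)-6-hydroxy-2-(2-hydroxypropan-2-yl)-7-(3-methylbut-2-en-1-yl)-4-(2-methylbut-3-yn-2-yloxy)-2,3-dihydro-1-benzofuran-5-yl]-3-methylbutan-1-one
Conditions: DBU, CuCl2 (cat.), MeCN, 0 → 23 °C; the O6 isomer, if formed, removed by chromatography
Reagents that add atoms: none
Why: Copper-catalysed O-propargylation of a phenol with a tertiary propargylic chloride; O6–H is buttressed by the C7 prenyl group into the chelate with the ketone, whereas O4, flanked only by the tied-back ring methylene, is the accessible nucleophile for the bulky electrophile, and the tertiary alcohol does not react.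

**Step 11**
Reactants: 16 1-[(2S)-6-hydroxy-2-(2-hydroxypropan-2-yl)-7-(3-methylbut-2-en-1-yl)-4-(2-methylbut-3-yn-2-yloxy)-2,3-dihydro-1-benzofuran-5-yl]-3-methylbutan-1-one
Product: 17 1-[(2S)-6-hydroxy-2-(2-hydroxypropan-2-yl)-4-(2-methylbut-3-en-2-yloxy)-7-(3-methylbut-2-en-1-yl)-2,3-dihydro-1-benzofuran-5-yl]-3-methylbutan-1-one
Conditions: H2 (1 atm), Pd/CaCO3 poisoned with Pb(OAc)2, quinoline, EtOAc, 23 °C
Reagents that add atoms: none
Why: Lindlar semi-hydrogenation stops at the terminal alkene and leaves the trisubstituted prenyl double bond, the ketone and the aryl ether untouched.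

**Step 12**
Reactants: 17 1-[(2S)-6-hydroxy-2-(2-hydroxypropan-2-yl)-4-(2-methylbut-3-en-2-yloxy)-7-(3-methylbut-2-en-1-yl)-2,3-dihydro-1-benzofuran-5-yl]-3-methylbutan-1-one
Product: 18 (2S,3aS)-6-hydroxy-2-(2-hydroxypropan-2-yl)-5-(3-methylbutanoyl)-3a,7-bis(3-methylbut-2-en-1-yl)-3,3a-dihydro-1-benzofuran-4(2H)-one (CNP0203294.1)
Conditions: toluene, 110 °C
Reagents that add atoms: none
Why: Aromatic Claisen rearrangement onto the substituted ortho carbon (dearomatising ortho-Claisen): the chair-like [3,3] shift turns the O-bound 1,1-dimethylallyl group into a C3a-bound 3-methylbut-2-enyl group while C4 becomes the ketone; the other ortho carbon bears the acyl group and the para carbon C7 is blocked, so no onward Cope shift can rearomatise, the product is a stable enolised β-triketone, and the allyl unit is delivered suprafacially to the face of C3a anti to the C2 carbinol side chain, which sets (3aS).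

**Compound list**
1 | phloroglucinol (benzene-1,3,5-triol) | Oc1cc(O)cc(O)c1 | starting material
2 | isovaleryl chloride (3-methylbutanoyl chloride) | CC(C)CC(Cl)=O | starting material
3 | 1-(2,4,6-trihydroxyphenyl)-3-methylbutan-1-one | CC(C)CC(=O)c1c(O)cc(O)cc1O | intermediate
4 | 3-chloro-3-methylbut-1-yne | CC(C)(Cl)C#C | starting material
5 | 1-[2,6-dihydroxy-4-(2-methylbut-3-yn-2-yloxy)phenyl]-3-methylbutan-1-one | CC(C)CC(=O)c1c(O)cc(OC(C)(C)C#C)cc1O | intermediate
6 | 1-[2,6-bis(methoxymethoxy)-4-(2-methylbut-3-yn-2-yloxy)phenyl]-3-methylbutan-1-one | CC(C)CC(=O)c1c(OCOC)cc(OC(C)(C)C#C)cc1OCOC | intermediate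
7 | 1-[5,7-bis(methoxymethoxy)-2,2-dimethyl-2H-chromen-6-yl]-3-methylbutan-1-one | CC(C)CC(=O)c1c(OCOC)cc2OC(C)(C)C=Cc2c1OCOC | intermediate
8 | 1-[(3R,4R)-3,4-epoxy-5,7-bis(methoxymethoxy)-2,2-dimethyl-3,4-dihydro-2H-chromen-6-yl]-3-methylbutan-1-one | CC(C)CC(=O)c1c(OCOC)cc2OC(C)(C)[C@@H]3O[C@@H]3c2c1OCOC | intermediate
9 | 1-[(3R)-3-hydroxy-5,7-bis(methoxymethoxy)-2,2-dimethyl-3,4-dihydro-2H-chromen-6-yl]-3-methylbutan-1-one | CC(C)CC(=O)c1c(OCOC)cc2OC(C)(C)[C@H](O)Cc2c1OCOC | intermediate
10 | (3R)-5,7-bis(methoxymethoxy)-2,2-dimethyl-6-(3-methylbutanoyl)-3,4-dihydro-2H-chromen-3-yl trifluoromethanesulfonate | CC(C)CC(=O)c1c(OCOC)cc2OC(C)(C)[C@H](OS(=O)(=O)C(F)(F)F)Cc2c1OCOC | intermediate (not isolated)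
11 | bicyclic aryloxiranium ion: O1 bridges the CMe2 carbon and the former carbinol carbon, which is now (S) | CC(C)CC(=O)c1c(OCOC)cc2c(c1OCOC)C[C@@H]3[O+]2C3(C)C | intermediate (not isolated)
12 | 1-[(2S)-2-(2-hydroxypropan-2-yl)-4,6-bis(methoxymethoxy)-2,3-dihydro-1-benzofuran-5-yl]-3-methylbutan-1-one | CC(C)CC(=O)c1c(OCOC)cc2O[C@H](C(C)(C)O)Cc2c1OCOC | intermediate
13 | 1-[(2S)-4,6-dihydroxy-2-(2-hydroxypropan-2-yl)-2,3-dihydro-1-benzofuran-5-yl]-3-methylbutan-1-one | CC(C)CC(=O)c1c(O)cc2O[C@H](C(C)(C)O)Cc2c1O | intermediate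
14 | prenyl bromide (1-bromo-3-methylbut-2-ene) | CC(C)=CCBr | starting material
15 | 1-[(2S)-4,6-dihydroxy-2-(2-hydroxypropan-2-yl)-7-(3-methylbut-2-en-1-yl)-2,3-dihydro-1-benzofuran-5-yl]-3-methylbutan-1-one | CC(C)CC(=O)c1c(O)c(CC=C(C)C)c2O[C@H](C(C)(C)O)Cc2c1O | intermediate
16 | 1-[(2S)-6-hydroxy-2-(2-hydroxypropan-2-yl)-7-(3-methylbut-2-en-1-yl)-4-(2-methylbut-3-yn-2-yloxy)-2,3-dihydro-1-benzofuran-5-yl]-3-methylbutan-1-one | CC(C)CC(=O)c1c(O)c(CC=C(C)C)c2O[C@H](C(C)(C)O)Cc2c1OC(C)(C)C#C | intermediate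
17 | 1-[(2S)-6-hydroxy-2-(2-hydroxypropan-2-yl)-4-(2-methylbut-3-en-2-yloxy)-7-(3-methylbut-2-en-1-yl)-2,3-dihydro-1-benzofuran-5-yl]-3-methylbutan-1-one | CC(C)CC(=O)c1c(O)c(CC=C(C)C)c2O[C@H](C(C)(C)O)Cc2c1OC(C)(C)C=C | intermediate
18 | (2S,3aS)-6-hydroxy-2-(2-hydroxypropan-2-yl)-5-(3-methylbutanoyl)-3a,7-bis(3-methylbut-2-en-1-yl)-3,3a-dihydro-1-benzofuran-4(2H)-one | CC(C)=CCC1=C2O[C@H](C(C)(C)O)C[C@]2(CC=C(C)C)C(=O)C(C(=O)CC(C)C)=C1O | target

**Totals**
Total step count: 12. Longest linear sequence: 12 steps (1 → 18).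

**Steps most likely to fail**

1. Step 10 – etherification at the wrong oxygen (O6) or at carbon instead of at O4. The fallback uses orthogonal protection so that O4 is the only free phenol when the tertiary ether is made. It sets out from 13, where O6 is flanked only by C7–H and is the more accessible phenol.
   - MOMCl (1 equiv), i-Pr2NEt, CH2Cl2, 0 °C should give 1-[(2S)-4-hydroxy-2-(2-hydroxypropan-2-yl)-6-(methoxymethoxy)-2,3-dihydro-1-benzofuran-5-yl]-3-methylbutan-1-one F1.
   - Prenyl bromide 14, K2CO3, DMF, 50 °C should give the 4-O-(3-methylbut-2-enyl) ether F2.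
   - Heating in N,N-diethylaniline at 190 °C should carry the prenyl group by a Claisen–Cope (para-Claisen) sequence through C3a to the free para carbon and give the 7-prenyl 4-phenol F3.
   - Compound 4, DBU and CuCl2 (cat.) in MeCN should give the 4-O-(2-methylbut-3-yn-2-yl) ether F4.
   - Semi-hydrogenation over Pd/CaCO3 poisoned with Pb(OAc)2 should give the 1,1-dimethylallyl ether F5.
   - Heating in toluene should give the dearomatised 6-O-methoxymethyl enol ether F6.
   - HCl (aq) in THF at 23 °C removes the acetal, and the route is rejoined at 18.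

2. Step 12 – delivery of the allyl unit to both faces of C3a (poor facial selectivity). The fallback enlarges the shielding group at C2 and sets out from 16.
   - TESOTf and 2,6-lutidine in CH2Cl2 should give the bis(triethylsilyl) ether (tertiary oxygen and O6) F7.
   - Semi-hydrogenation as in step 11 should give the 1,1-dimethylallyl ether F8.
   - The Claisen shift in toluene should give the bis-silylated dienone F9, in which the bulkier CMe2OSiEt3 group should block the syn face more strongly.
   - HF·pyridine in THF removes both silyl groups and returns the route at 18.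

3. Step 7 – proton loss from the tertiary cation (elimination to an isopropenyl group) outrunning capture by water. The fallback makes elimination the intended outcome and sets out from 9.
   - Triflation and rearrangement without water (Tf2O, excess 2,6-lutidine, CH2Cl2, −78 → 23 °C) should give, with the same inversion, 1-[(2S)-4,6-bis(methoxymethoxy)-2-(prop-1-en-2-yl)-2,3-dihydro-1-benzofuran-5-yl]-3-methylbutan-1-one F10.
   - Mukaiyama hydration (Co(acac)2, PhSiH3, O2, i-PrOH, 23 °C) then places the hydroxyl on the tertiary carbon, and the route is rejoined at 12.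

**Further compounds**
F1 | step 10 | 1-[(2S)-4-hydroxy-2-(2-hydroxypropan-2-yl)-6-(methoxymethoxy)-2,3-dihydro-1-benzofuran-5-yl]-3-methylbutan-1-one | CC(C)CC(=O)c1c(OCOC)cc2O[C@H](C(C)(C)O)Cc2c1O
F2 | step 10 | 1-[(2S)-2-(2-hydroxypropan-2-yl)-6-(methoxymethoxy)-4-(3-methylbut-2-enyloxy)-2,3-dihydro-1-benzofuran-5-yl]-3-methylbutan-1-one | CC(C)CC(=O)c1c(OCOC)cc2O[C@H](C(C)(C)O)Cc2c1OCC=C(C)C
F3 | step 10 | 1-[(2S)-4-hydroxy-2-(2-hydroxypropan-2-yl)-6-(methoxymethoxy)-7-(3-methylbut-2-en-1-yl)-2,3-dihydro-1-benzofuran-5-yl]-3-methylbutan-1-one | CC(C)CC(=O)c1c(OCOC)c(CC=C(C)C)c2O[C@H](C(C)(C)O)Cc2c1O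
F4 | step 10 | 1-[(2S)-2-(2-hydroxypropan-2-yl)-6-(methoxymethoxy)-7-(3-methylbut-2-en-1-yl)-4-(2-methylbut-3-yn-2-yloxy)-2,3-dihydro-1-benzofuran-5-yl]-3-methylbutan-1-one | CC(C)CC(=O)c1c(OCOC)c(CC=C(C)C)c2O[C@H](C(C)(C)O)Cc2c1OC(C)(C)C#C
F5 | step 10 | 1-[(2S)-2-(2-hydroxypropan-2-yl)-6-(methoxymethoxy)-4-(2-methylbut-3-en-2-yloxy)-7-(3-methylbut-2-en-1-yl)-2,3-dihydro-1-benzofuran-5-yl]-3-methylbutan-1-one | CC(C)CC(=O)c1c(OCOC)c(CC=C(C)C)c2O[C@H](C(C)(C)O)Cc2c1OC(C)(C)C=C
F6 | step 10 | (2S,3aS)-2-(2-hydroxypropan-2-yl)-6-(methoxymethoxy)-5-(3-methylbutanoyl)-3a,7-bis(3-methylbut-2-en-1-yl)-3,3a-dihydro-1-benzofuran-4(2H)-one | CC(C)=CCC1=C2O[C@H](C(C)(C)O)C[C@]2(CC=C(C)C)C(=O)C(C(=O)CC(C)C)=C1OCOC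
F7 | step 12 | 1-[(2S)-7-(3-methylbut-2-en-1-yl)-4-(2-methylbut-3-yn-2-yloxy)-6-(triethylsilyloxy)-2-[2-(triethylsilyloxy)propan-2-yl]-2,3-dihydro-1-benzofuran-5-yl]-3-methylbutan-1-one | CC(C)CC(=O)c1c(O[Si](CC)(CC)CC)c(CC=C(C)C)c2O[C@H](C(C)(C)O[Si](CC)(CC)CC)Cc2c1OC(C)(C)C#C
F8 | step 12 | 1-[(2S)-4-(2-methylbut-3-en-2-yloxy)-7-(3-methylbut-2-en-1-yl)-6-(triethylsilyloxy)-2-[2-(triethylsilyloxy)propan-2-yl]-2,3-dihydro-1-benzofuran-5-yl]-3-methylbutan-1-one | CC(C)CC(=O)c1c(O[Si](CC)(CC)CC)c(CC=C(C)C)c2O[C@H](C(C)(C)O[Si](CC)(CC)CC)Cc2c1OC(C)(C)C=C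
F9 | step 12 | (2S,3aS)-5-(3-methylbutanoyl)-3a,7-bis(3-methylbut-2-en-1-yl)-6-(triethylsilyloxy)-2-[2-(triethylsilyloxy)propan-2-yl]-3,3a-dihydro-1-benzofuran-4(2H)-one | CC(C)=CCC1=C2O[C@H](C(C)(C)O[Si](CC)(CC)CC)C[C@]2(CC=C(C)C)C(=O)C(C(=O)CC(C)C)=C1O[Si](CC)(CC)CC
F10 | step 7 | 1-[(2S)-4,6-bis(methoxymethoxy)-2-(prop-1-en-2-yl)-2,3-dihydro-1-benzofuran-5-yl]-3-methylbutan-1-one | CC(C)CC(=O)c1c(OCOC)cc2O[C@H](C(C)=C)Cc2c1OCOC
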